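I had to choose one vessel for this charge, and I judged it by the share of product among what became product or trapped intermediate.

    substrate + free catalyst ⇌ free catalyst + open intermediate (K1 = 0.267, k1 = 33.3 /M/min)
    second catalyst + open intermediate ⇌ catalyst intermediate (K2 = 0.986 /M, k2 = 203 /M/min)
    reagent + catalyst intermediate → second catalyst + product (k3 = 57.0 /M/min)
    open intermediate + capture agent → trapped intermediate (k4 = 0.526 /M/min)

| flask | substrate | reagent | capture agent | free catalyst | second catalyst | time | remark |
|---|---|---|---|---|---|---|---|
| gamma | 0.89 M | 1.30 equiv | 0.0445 M | 0.1 mol% | 0.05 mol% | 15 min | a closed flask charged with all of it at once and left for 15 min |
| epsilon | 0.89 M | 1.30 equiv | 0.0445 M | 0.1 mol% | 0.05 mol% | 15 min | a tube with plug flow, the mixed feed as stated, residence time 15 min |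
| zeta | 0.89 M | 1.30 equiv | 0.0445 M | 0.1 mol% | 0.05 mol% |  | a single well-mixed tank run continuously and read at steady state, 15 min in it on average |
| beta | 0.89 M | 1.30 equiv | 0.0445 M | 0.1 mol% | 0.05 mol% |  | one stirred flow tank at steady state, fed with the mixture as stated, mean residence time 75.0 min |

- the stated concentrations are those of everything mixed, before any reaction; amounts are the same in each set-up
- run time (gamma): 15 min

- the set-up with the highest share of product in all that became product or trapped intermediate, at the outlet or at the end ("none" if the first two lie within 2 percentage points) (gamma / epsilon / zeta / beta / none)
- share of product in all that became product or trapped intermediate, at the outlet or at the end, gamma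
- share of product in all that became product or trapped intermediate, at the outlet or at the end, epsilon
- share of product in all that became product or trapped intermediate, at the outlet or at the end, zeta
- share of product in all that became product or trapped intermediate, at the outlet or at the end, beta

I first looked for the concentration that sets the order of the rate. Second catalyst binds open intermediate, and reagent then releases product. With reagent at its charge, the rate of that path bends at a saturation level H of 1.34 M of open intermediate. Open intermediate stays under its step-1 equilibrium level O, 0.188 M, which is less than H. So the product path stays close to first order in open intermediate (pseudo-first-order), like the capture path, and open intermediate cancels between them.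

Product then forms against trapped intermediate as B to the capture agent present, where B, the balance level, is the capture agent concentration at which both paths run level: 0.0365 M. I took open intermediate at O here. The charge of capture agent, 0.0445 M, stands above B, so capture leads at the start.

In gamma and epsilon, open intermediate climbs toward O with rate constant 0.141 /min. Summed over the run, that gives a capture exposure x of 0.863. In this estimate capture agent falls as exp(-x), and product grows as B times x, so I got 55.1 % for gamma and 55.1 % for epsilon.

Zeta and beta each work at their outlet level T of capture agent, so I took each share as B/(B+T). Balances of substrate and open intermediate gave open intermediate at 0.112 M in zeta and 0.122 M in beta. I then reckoned capture agent at 0.0236 M in zeta and 0.007647 M in beta. My shares were 60.8 % for zeta and 82.7 % for beta. My choice was beta.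

The forecast named beta, with 55 % for gamma, 55 % for epsilon, 60.7 % for zeta and 81.2 % for beta. It began: “The fast second catalyst can be put in steady state”. My beta share stood higher than its value.

The simulation gave beta, with 54.9 % for gamma, 54.9 % for epsilon, 60.7 % for zeta and 81.2 % for beta.

Epsilon ended with capture agent at 0.0211 M, below B. The neighbour of epsilon was charged with 0.02 mol% of second catalyst. With open intermediate held at O, B scales with second catalyst, so for that neighbour I reckoned it at 0.0146 M, below the capture agent charge. With the same x, I reckoned 32.9 %. That neighbour gave 33.1 %, with product at 1.34 % of the substrate charged, against 3.20 % in epsilon.

(The rate constants are made up; what happens was integrated by code.)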